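**Retrosynthetic overview**
- The target is opened at O1–C2 and at the C3–O bond to an α-methylene deoxybenzoin (a 2-aryl-1-arylprop-2-en-1-one). In one flask, a catalytic asymmetric nucleophilic epoxidation builds the (R)-oxirane and sets C3, then fluoride frees a ring-A phenoxide that opens the oxirane (6-endo) and closes ring C, with global desilylation in the same operation.
- The enone comes from Mannich α-methylenation of a deoxybenzoin, itself made by palladium-catalysed α-arylation of silylated phloroacetophenone (ring A) with a ring-B aryl bromide.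
- The ring-B bromide comes from an aromatic Claisen rearrangement of the prenyl ether of 4-bromo-3-methoxyphenol (reverse-prenyl group), silylated in situ.
- Ring order: rings A and B are bought as arenes; the oxirane forms first and ring C second, both in the last operation.

Assumption: the three starting materials are catalogue chemicals, and the absolute sense of induction in the key step is fixed by the choice of ligand antipode (to be established on the first run).

**Step 1**
Reactants: 1 4-bromo-3-methoxyphenol; 2 1-bromo-3-methylbut-2-ene (prenyl bromide)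
Product: 3 1-bromo-2-methoxy-4-[(3-methylbut-2-en-1-yl)oxy]benzene
Conditions: K2CO3, acetone, reflux
Reagents that add atoms: none
Why: Williamson etherification, SN2 attack of the phenoxide on the primary allylic bromide, with O-alkylation dominant under K2CO3/acetone.

**Step 2**
Reactants: 3 1-bromo-2-methoxy-4-[(3-methylbut-2-en-1-yl)oxy]benzene
Product: 5 [4-bromo-5-methoxy-2-(2-methylbut-3-en-2-yl)phenoxy](tert-butyl)dimethylsilane, via Claisen phenol 4 (not isolated)
Conditions: MTBSTFA (1.5 equiv), PhNEt2, 195 °C, sealed tube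
Reagents that add atoms: N-(tert-butyldimethylsilyl)-N-methyltrifluoroacetamide (MTBSTFA), CN(C(=O)C(F)(F)F)[Si](C)(C)C(C)(C)C
Why: Aromatic Claisen ([3,3]) rearrangement of the aryl prenyl ether puts the 1,1-dimethylallyl group on the ortho carbon para to OMe (the other ortho carbon is flanked by OMe, the para carbon carries Br), and thermal silyl transfer from MTBSTFA traps phenol 4 at once, which blocks the abnormal Claisen and dihydrobenzofuran side reactions.

**Step 3**
Reactants: 6 1-(2,4,6-trihydroxyphenyl)ethan-1-one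
Product: 7 1-{2,4,6-tris[(triisopropylsilyl)oxy]phenyl}ethan-1-one
Conditions: TIPSOTf (3.5 equiv), 2,6-lutidine, CH2Cl2, 0 °C → rt
Reagents that add atoms: triisopropylsilyl trifluoromethanesulfonate, CC(C)[Si](OS(=O)(=O)C(F)(F)F)(C(C)C)C(C)C
Why: Silyl etherification of all three phenols with the silyl triflate; TIPS is used on ring A because its O-to-O migration onto a ketone enolate and its cleavage by base are slow, while fluoride still removes it easily.

**Step 4**
Reactants: 7 1-{2,4,6-tris[(triisopropylsilyl)oxy]phenyl}ethan-1-one (1.2 equiv); 5 [4-bromo-5-methoxy-2-(2-methylbut-3-en-2-yl)phenoxy](tert-butyl)dimethylsilane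
Product: 8 2-{4-[(tert-butyldimethylsilyl)oxy]-2-methoxy-5-(2-methylbut-3-en-2-yl)phenyl}-1-{2,4,6-tris[(triisopropylsilyl)oxy]phenyl}ethan-1-one
Conditions: Pd(OAc)2 (5 mol %), XPhos (10 mol %), K3PO4, toluene, 80 °C
Reagents that add atoms: none
Why: Buchwald–Hartwig-type palladium-catalysed ketone α-arylation (oxidative addition of 5, palladium enolate from the methyl ketone, reductive elimination); the weak insoluble base spares the aryl silyl ethers and the ortho-methoxy group disfavours a second arylation.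

**Step 5**
Reactants: 8 2-{4-[(tert-butyldimethylsilyl)oxy]-2-methoxy-5-(2-methylbut-3-en-2-yl)phenyl}-1-{2,4,6-tris[(triisopropylsilyl)oxy]phenyl}ethan-1-one
Product: 9 2-{4-[(tert-butyldimethylsilyl)oxy]-2-methoxy-5-(2-methylbut-3-en-2-yl)phenyl}-1-{2,4,6-tris[(triisopropylsilyl)oxy]phenyl}prop-2-en-1-one
Conditions: CH2(NMe2)2, Ac2O, THF, 60 °C
Reagents that add atoms: N,N,N′,N′-tetramethylmethanediamine, CN(C)CN(C)C
Why: Mannich α-methylenation: the enol of 8 is aminomethylated by the iminium ion formed from the aminal and Ac2O, and the N-acetylated Mannich base eliminates (E1cB) to the 1,1-disubstituted enone, with liberated amine scavenged as its acetamide; no stereocentre is formed.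

**Step 6**
Reactants: 9 2-{4-[(tert-butyldimethylsilyl)oxy]-2-methoxy-5-(2-methylbut-3-en-2-yl)phenyl}-1-{2,4,6-tris[(triisopropylsilyl)oxy]phenyl}prop-2-en-1-one
Product: 12 (3R)-3,5,7-trihydroxy-3-[4-hydroxy-2-methoxy-5-(2-methylbut-3-en-2-yl)phenyl]-2,3-dihydro-4H-chromen-4-one, via silylated epoxide 10 (not isolated), via chromanone silyl ether 11 (not isolated)
Conditions: Sc(OTf)3 (10 mol %), chiral N,N′-dioxide ligand (10 mol %, antipode giving the (R)-epoxide; C2-symmetric, from pipecolic acid, 2,6-diisopropylanilide arms, propane-1,3-diyl linker), 30% aq. H2O2 (1.5 equiv), THF, 0 °C; Me2S; then TBAF (3.2 equiv), −40 → 0 °C; then TBAF (1.5 equiv), rt; AcOH; all under argon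
Reagents that add atoms: hydrogen peroxide, OO
Why: Proposed new method: hydrogen peroxide activated on the chiral N,N′-dioxide–Sc(OTf)3 complex adds to the unhindered CH2 terminus of the enone (Weitz–Scheffer manifold) and the scandium-bound enolate closes onto the proximal peroxide oxygen inside the ligand pocket, so this ring closure sets the quaternary centre as the (R)-epoxide 10; fluoride then unmasks the ring-A phenoxides first (ethers of acidic acyl-phenols), and an ortho phenoxide (the two are equivalent) opens the oxirane at its primary CH2 carbon in a 6-endo SN2 step that closes ring C without touching the C3–O bond, so the (R) configuration is carried into 11, and the hindered ring-B silyl ether is cleaved last so that no para-phenoxide (quinone-methide opening, racemisation) sits next to an intact epoxide; the closest known reaction types are the chiral N,N′-dioxide–Sc(OTf)3/H2O2 epoxidation of enones and the base-induced cyclisation of 2′-hydroxy-α-methylenedeoxybenzoin epoxides to racemic 3-hydroxyisoflavanones.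

**Compound list**
1 | 4-bromo-3-methoxyphenol | COc1cc(O)ccc1Br | starting material
2 | 1-bromo-3-methylbut-2-ene (prenyl bromide) | CC(C)=CCBr | starting material
3 | 1-bromo-2-methoxy-4-[(3-methylbut-2-en-1-yl)oxy]benzene | COc1cc(OCC=C(C)C)ccc1Br | intermediate
4 | 4-bromo-5-methoxy-2-(2-methylbut-3-en-2-yl)phenol | COc1cc(O)c(C(C)(C)C=C)cc1Br | intermediate (not isolated)
5 | [4-bromo-5-methoxy-2-(2-methylbut-3-en-2-yl)phenoxy](tert-butyl)dimethylsilane | COc1cc(O[Si](C)(C)C(C)(C)C)c(C(C)(C)C=C)cc1Br | intermediate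
6 | 1-(2,4,6-trihydroxyphenyl)ethan-1-one (2,4,6-trihydroxyacetophenone) | CC(=O)c1c(O)cc(O)cc1O | starting material
7 | 1-{2,4,6-tris[(triisopropylsilyl)oxy]phenyl}ethan-1-one | CC(=O)c1c(O[Si](C(C)C)(C(C)C)C(C)C)cc(O[Si](C(C)C)(C(C)C)C(C)C)cc1O[Si](C(C)C)(C(C)C)C(C)C | intermediate
8 | 2-{4-[(tert-butyldimethylsilyl)oxy]-2-methoxy-5-(2-methylbut-3-en-2-yl)phenyl}-1-{2,4,6-tris[(triisopropylsilyl)oxy]phenyl}ethan-1-one | O=C(Cc1cc(C(C)(C)C=C)c(O[Si](C)(C)C(C)(C)C)cc1OC)c1c(O[Si](C(C)C)(C(C)C)C(C)C)cc(O[Si](C(C)C)(C(C)C)C(C)C)cc1O[Si](C(C)C)(C(C)C)C(C)C | intermediate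
9 | 2-{4-[(tert-butyldimethylsilyl)oxy]-2-methoxy-5-(2-methylbut-3-en-2-yl)phenyl}-1-{2,4,6-tris[(triisopropylsilyl)oxy]phenyl}prop-2-en-1-one | C=C(C(=O)c1c(O[Si](C(C)C)(C(C)C)C(C)C)cc(O[Si](C(C)C)(C(C)C)C(C)C)cc1O[Si](C(C)C)(C(C)C)C(C)C)c1cc(C(C)(C)C=C)c(O[Si](C)(C)C(C)(C)C)cc1OC | intermediate
10 | [(2R)-2-{4-[(tert-butyldimethylsilyl)oxy]-2-methoxy-5-(2-methylbut-3-en-2-yl)phenyl}oxiran-2-yl]{2,4,6-tris[(triisopropylsilyl)oxy]phenyl}methanone | O=C(c1c(O[Si](C(C)C)(C(C)C)C(C)C)cc(O[Si](C(C)C)(C(C)C)C(C)C)cc1O[Si](C(C)C)(C(C)C)C(C)C)[C@@]1(c2cc(C(C)(C)C=C)c(O[Si](C)(C)C(C)(C)C)cc2OC)CO1 | intermediate (not isolated)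
11 | (3R)-3-{4-[(tert-butyldimethylsilyl)oxy]-2-methoxy-5-(2-methylbut-3-en-2-yl)phenyl}-3,5,7-trihydroxy-2,3-dihydro-4H-chromen-4-one | C=CC(C)(C)c1cc([C@@]2(O)COc3cc(O)cc(O)c3C2=O)c(OC)cc1O[Si](C)(C)C(C)(C)C | intermediate (not isolated)
12 | (3R)-3,5,7-trihydroxy-3-[4-hydroxy-2-methoxy-5-(2-methylbut-3-en-2-yl)phenyl]-2,3-dihydro-4H-chromen-4-one | C=CC(C)(C)c1cc([C@@]2(O)COc3cc(O)cc(O)c3C2=O)c(OC)cc1O | target

**Step count**
Total: 6 steps. Longest linear sequence: 5 steps (steps 1, 2, 4, 5, 6 from compound 1); the ring-A branch is one step (step 3).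

**Three steps most likely to fail, with fallbacks**

Step 6 (key cascade). The enantioselectivity is untested on a ketone flanked by two bulky silyloxy groups. The Lewis acid could also ionise the electron-rich aryl epoxide (Meinwald-type rearrangement), and early loss of the ring-B silyl group could erode ee through quinone-methide opening. The fallback sets out from 9 and comes back at 12 and gives up catalytic asymmetric induction. Compound 9 is epoxidised with t-BuOOH/DBU (racemic Weitz–Scheffer reaction) to the racemic silylated epoxide F1. In the same flask this is treated with TBAF as in the route; it passes through the racemic chromanone silyl ether F2 to the racemic target F3. The enantiomers are then separated by preparative chiral SFC on an amylose tris(3,5-dimethylphenylcarbamate) phase, giving 12 and the unwanted (3S)-enantiomer F4.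

Step 4 (α-arylation). The ketone enolate could pull a silyl group from an ortho oxygen (O-to-O migration), and both coupling partners are hindered. The fallback sets out from 7 and 5, comes back at 8 and avoids any ketone enolate under basic conditions. Compound 7 is oxidised with SeO2 (dioxane–H2O, reflux, Riley oxidation) to the arylglyoxal 2-oxo-2-{2,4,6-tris[(triisopropylsilyl)oxy]phenyl}acetaldehyde F5. Bromide 5 is converted with n-BuLi (THF, −78 °C) into {4-[(tert-butyldimethylsilyl)oxy]-2-methoxy-5-(2-methylbut-3-en-2-yl)phenyl}lithium F6. This adds to the aldehyde carbonyl of F5 (the ketone is shielded by its two ortho silyloxy groups), and the lithium alkoxide is acetylated in the same flask with Ac2O to the racemic α-acetoxy ketone 2-oxo-1-{4-[(tert-butyldimethylsilyl)oxy]-2-methoxy-5-(2-methylbut-3-en-2-yl)phenyl}-2-{2,4,6-tris[(triisopropylsilyl)oxy]phenyl}ethyl acetate F7. Reductive cleavage of the α-acetoxy group with SmI2 (THF–MeOH, −78 °C) gives 8.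

Step 2 (Claisen/silylation). Risks are partial rearrangement to the carbon between the two oxygens, deprenylation at 195 °C and incomplete silylation of the hindered phenol. The fallback sets out from 1, comes back at 5 and replaces the sigmatropic step by a cross-coupling. Compound 1 is iodinated with N-iodosuccinimide at the carbon ortho to OH and para to OMe to give 4-bromo-2-iodo-5-methoxyphenol F8. This is silylated (TBSCl, imidazole, DMF) to (4-bromo-2-iodo-5-methoxyphenoxy)(tert-butyl)dimethylsilane F9. F9 is then coupled chemoselectively at the C–I bond with prenylboronic acid pinacol ester, using Pd(OAc)2, a bulky biaryl phosphine chosen for γ-selective (branched) allyl transfer, and K3PO4; this installs the 1,1-dimethylallyl group and gives 5.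

**Further compounds**
F1 | step 6 | racemic (2-{4-[(tert-butyldimethylsilyl)oxy]-2-methoxy-5-(2-methylbut-3-en-2-yl)phenyl}oxiran-2-yl){2,4,6-tris[(triisopropylsilyl)oxy]phenyl}methanone | O=C(c1c(O[Si](C(C)C)(C(C)C)C(C)C)cc(O[Si](C(C)C)(C(C)C)C(C)C)cc1O[Si](C(C)C)(C(C)C)C(C)C)C1(c2cc(C(C)(C)C=C)c(O[Si](C)(C)C(C)(C)C)cc2OC)CO1
F2 | step 6 | racemic 3-{4-[(tert-butyldimethylsilyl)oxy]-2-methoxy-5-(2-methylbut-3-en-2-yl)phenyl}-3,5,7-trihydroxy-2,3-dihydro-4H-chromen-4-one | C=CC(C)(C)c1cc(C2(O)COc3cc(O)cc(O)c3C2=O)c(OC)cc1O[Si](C)(C)C(C)(C)C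
F3 | step 6 | racemic 3,5,7-trihydroxy-3-[4-hydroxy-2-methoxy-5-(2-methylbut-3-en-2-yl)phenyl]-2,3-dihydro-4H-chromen-4-one | C=CC(C)(C)c1cc(C2(O)COc3cc(O)cc(O)c3C2=O)c(OC)cc1O
F4 | step 6 | (3S)-3,5,7-trihydroxy-3-[4-hydroxy-2-methoxy-5-(2-methylbut-3-en-2-yl)phenyl]-2,3-dihydro-4H-chromen-4-one | C=CC(C)(C)c1cc([C@]2(O)COc3cc(O)cc(O)c3C2=O)c(OC)cc1O
F5 | step 4 | 2-oxo-2-{2,4,6-tris[(triisopropylsilyl)oxy]phenyl}acetaldehyde | O=CC(=O)c1c(O[Si](C(C)C)(C(C)C)C(C)C)cc(O[Si](C(C)C)(C(C)C)C(C)C)cc1O[Si](C(C)C)(C(C)C)C(C)C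
F6 | step 4 | {4-[(tert-butyldimethylsilyl)oxy]-2-methoxy-5-(2-methylbut-3-en-2-yl)phenyl}lithium | [Li]c1cc(C(C)(C)C=C)c(O[Si](C)(C)C(C)(C)C)cc1OC
F7 | step 4 | racemic 2-oxo-1-{4-[(tert-butyldimethylsilyl)oxy]-2-methoxy-5-(2-methylbut-3-en-2-yl)phenyl}-2-{2,4,6-tris[(triisopropylsilyl)oxy]phenyl}ethyl acetate | CC(=O)OC(C(=O)c1c(O[Si](C(C)C)(C(C)C)C(C)C)cc(O[Si](C(C)C)(C(C)C)C(C)C)cc1O[Si](C(C)C)(C(C)C)C(C)C)c1cc(C(C)(C)C=C)c(O[Si](C)(C)C(C)(C)C)cc1OC
F8 | step 2 | 4-bromo-2-iodo-5-methoxyphenol | COc1cc(O)c(I)cc1Br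
F9 | step 2 | (4-bromo-2-iodo-5-methoxyphenoxy)(tert-butyl)dimethylsilane | COc1cc(O[Si](C)(C)C(C)(C)C)c(I)cc1Br
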